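I was asked how much target the red flask would hold at 5.0 d, and how near saturation its dissolved gas would stand.

| setting | red | teal | flask |
|---|---|---|---|
| substrate | 0.20 M | 0.30 M | 0.20 M |
| gas phase | 6.9 mM (held) | 6.9 mM (held) | 6.9 mM (held) |
| free catalyst | 0.62 mM | 0.62 mM | 0.62 mM |
| remark | the very flask that is asked about, followed so far | run made earlier |  |
| time |  |  | 5.0 d |

| run | time / d | target / % | substrate / % |
|---|---|---|---|
| red | 0.625 | 72.0 | 28.6 |
| red | 1.25 | 86.3 | 13.7 |
| red | 2.08 | 90.0 | 11.3 |
| red | 2.50 | 88.2 | 10.9 |
| teal | 0.417 | 44.9 | 54.7 |
| teal | 0.833 | 73.2 | 26.4 |
| teal | 2.00 | 88.3 | 12.1 |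
| teal | 5.00 | 88.3 | 10.8 |

(readings scatter by 0.5 percentage points)

- at the start none of the gas is dissolved
- the earlier runs were read with a standard deviation of 0.5 percentage points
- candidate steps: gas phase <-> dissolved gas; dissolved gas + free catalyst -> spent catalyst; substrate + dissolved gas + free catalyst -> free catalyst + target; substrate + dissolved gas -> uncatalysed product

* amount of target at 5.0 d, in percent of the substrate charged
* concentration of dissolved gas in solution at 5.0 d, in percent of saturation

Red and teal differ in their substrate charge, 0.20 M against 0.30 M, yet red had 10.9% of its substrate left at 2.50 d and teal 10.8% at 5.00 d, the same share within the scatter. In amount, at those last readings teal held more target than red, 0.265 M against 0.176 M, from the same 0.62 mM of free catalyst, so the catalyst did not stop after a set number of turns.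

I read it this way: the catalytic step and the death of the catalyst (deactivation) both need dissolved gas and free catalyst, so these cancel in the ratio of the two steps and c(substrate) remains. Each bit of catalyst lost then costs a fixed share of the substrate, not a fixed amount. I called the reach of the catalyst the natural log of charged over final c(substrate), divided by charged c(free catalyst), which teal puts at 3.59 mM⁻¹. Red holds the same c(free catalyst), so I expected 10.8% of its substrate left and about 89.2% as target; the reach says nothing about the gas. The forecast gave 89% of target and 99% of saturation, holding that “catalysis and deactivation both scale with dissolved gas”.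

The red flask gave 88.5% of target and 99.9% of saturation at 5.00 d, with 11% of its substrate left against my 10.8%, so the forecast stood.

    gas phase ⇌ dissolved gas, rate k1*(csat - [dissolved gas]) (kL = 0.0463 min⁻¹)
    dissolved gas + free catalyst → spent catalyst (k = 0.280 M⁻¹ min⁻¹)
    substrate + dissolved gas + free catalyst → free catalyst + target (k = 983 M⁻² min⁻¹)
    substrate + dissolved gas → uncatalysed product (k = 0.00108 M⁻¹ min⁻¹)

For the target to move 5 points from the red flask's value, that flask needed a free catalyst charge of 0.516 mM or 0.784 mM, or a time as early as 1.02 d. The same reach on the neighbouring flask, charged like red but with 1.5 × 10⁻⁴ M of free catalyst, gives 58.4% of its substrate left, and that flask held 56% at 5.00 d, with 40.8% as target and 3.10% as uncatalysed product.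

The numbers in the tables are simulated on assumed constants; the scatter is artificial.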